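## Retrosynthetic overview

1. Ring T (O1, C2, C3, C4, C5) is 2,3-trans, 3,4-trans, 4,5-cis, that is (2S,3S,4S,5R). C2 carries the para-oxygenated ring A anti to the C3 methyl, so O1–C2 is cut last, back to the p-quinone methide of ring A and the C5 hydroxyl of an acyclic phenol alcohol.
2. The phenol alcohol is cut at C2–ring A by an sp3–sp2 Negishi coupling. C2 arrives as a plain CH2, with no oxygen and no stereocentre.
3. C4 and C5 come from a (Z)-crotylboration of the ring B aldehyde. C3 comes from methylation of a temporary γ-lactone.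
4. Both erythro (7R,8S) side chains come from one lactate-derived α-tosyloxy ketone, by SN2 inversion at C8 and chelate-controlled reduction at C7. The ring B chain is made first and the ring A chain after ring closure.
5. Ring order: the temporary lactone (closed in step 10, opened in step 12), then ring T (step 19), the only ring that has to be built.

Key step: step 19

Remark on labels:
- Ring A is the aryl on C2 and ring B the aryl on C5. Rings C and D are the 3,4-dimethoxyphenyl rings of the side chains on ring B and ring A.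
- C7 is the side-chain carbinol carbon and C8 the aryloxy-bearing carbon.
- ArB stands for 4-{[(1R,2S)-1-(tert-butyldimethylsilyloxy)-1-(3,4-dimethoxyphenyl)propan-2-yl]oxy}-3-methoxyphenyl.
- BEMP is 2-tert-butylimino-2-diethylamino-1,3-dimethylperhydro-1,3,2-diazaphosphorine.

## Route

Step 1
Reactants: 1 methyl (R)-lactate
Product: 2 (R)-2-hydroxy-N-methoxy-N-methylpropanamide
Conditions: MeNH(OMe)·HCl, i-PrMgCl, THF, −20 to 0 °C
Reagents that add atoms: N,O-dimethylhydroxylamine hydrochloride, CNOC.Cl
Why: Weinreb amide formation by magnesium amide aminolysis takes place at the acyl carbon only, so the lactate stereocentre should stay untouched.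

Step 2
Reactants: 2 (R)-2-hydroxy-N-methoxy-N-methylpropanamide; 3 4-bromo-1,2-dimethoxybenzene
Product: 5 (R)-1-(3,4-dimethoxyphenyl)-2-hydroxypropan-1-one, via 3,4-dimethoxyphenylmagnesium bromide 4 (not isolated)
Conditions: 3 (2.5 equiv), Mg, THF, reflux; then 2, THF, 0 °C; aq NH4Cl
Reagents that add atoms: none
Why: In this Weinreb ketone synthesis one equivalent of 4 deprotonates the hydroxyl and a second adds once to a chelated tetrahedral adduct that collapses only on quench, so neither over-addition nor loss of configuration is expected.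

Step 3
Reactants: 5 (R)-1-(3,4-dimethoxyphenyl)-2-hydroxypropan-1-one
Product: 6 (R)-1-(3,4-dimethoxyphenyl)-1-oxopropan-2-yl 4-methylbenzenesulfonate
Conditions: TsCl, pyridine, CH2Cl2, 0 °C to rt
Reagents that add atoms: p-toluenesulfonyl chloride, Cc1ccc(S(=O)(=O)Cl)cc1
Why: O-sulfonylation leaves the C8–O bond intact, so the (R) configuration is kept and C8 becomes an activated SN2 centre.

Step 4
Reactants: 6 (R)-tosyloxy ketone; 7 4-bromo-2-methoxyphenol
Product: 8 (S)-2-(4-bromo-2-methoxyphenoxy)-1-(3,4-dimethoxyphenyl)propan-1-one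
Conditions: BEMP (1.0 equiv), 7 (1.05 equiv), CH2Cl2, rt
Reagents that add atoms: none
Why: SN2 etherification of the α-keto tosylate by the phenoxide inverts C8 to (S), and since the phosphazene base is fully consumed by the phenol no free base remains to enolise the ketone.

Step 5
Reactants: 8 (S)-aryloxy ketone
Product: 9 (1R,2S)-2-(4-bromo-2-methoxyphenoxy)-1-(3,4-dimethoxyphenyl)propan-1-ol (erythro)
Conditions: Zn(BH4)2 (ethereal stock solution), Et2O–CH2Cl2, −20 °C
Reagents that add atoms: none
Why: In this Cram-chelate reduction zinc ties the carbonyl oxygen to the aryloxy oxygen (helped by the ortho methoxy group) and hydride enters from the face that carries the C8 hydrogen, which sets (7R) and so the erythro pair.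

Step 6
Reactants: 9 erythro alcohol
Product: 10 ArB–Br, the tert-butyldimethylsilyl ether of 9
Conditions: TBSOTf, 2,6-lutidine, CH2Cl2, 0 °C
Reagents that add atoms: tert-butyldimethylsilyl triflate, CC(C)(C)[Si](C)(C)OS(=O)(=O)C(F)(F)F
Why: Silylation at oxygen under buffered conditions masks the C7 hydroxyl against the organolithium, enolate and hydride steps without touching C7 or C8.

Step 7
Reactants: 10 ArB–Br
Product: 12 ArB–CHO (ring B benzaldehyde), via aryllithium 11 (not isolated)
Conditions: n-BuLi, THF, −78 °C; DMF, −78 to 0 °C; aq NH4Cl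
Reagents that add atoms: N,N-dimethylformamide, CN(C)C=O
Why: Bromine–lithium exchange followed by formylation with DMF is fast at low temperature and is tolerated by the aryl ethers and the silyl ether.

Step 8
Reactants: 12 ArB–CHO; 13 cis-2-butene
Product: 16 (1R,2S)-1-ArB-2-methylbut-3-en-1-ol, via (Z)-crotylpotassium 14 (not isolated), via (Z)-crotyldiisopinocampheylborane 15 (not isolated)
Conditions: 13, n-BuLi, KOt-Bu, THF, −78 to −45 °C; (+)-Ipc2BOMe, −78 °C; BF3·OEt2; 12, −78 °C; NaOH, H2O2, 0 °C to rt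
Reagents that add atoms: none
Why: Brown asymmetric crotylboration runs through a closed chair transition state in which the (Z)-crotyl geometry gives the syn C4/C5 pair and the (−)-α-pinene-derived ligands direct attack to the Re face of the aldehyde, which sets C5 (R) and C4 (S) under reagent control far from the side-chain stereocentres.

Step 9
Reactants: 16 homoallylic alcohol
Product: 18 (1R,2S)-1-ArB-2-methylbutane-1,4-diol, via B-alkyl-9-BBN adduct 17 (not isolated)
Conditions: 9-BBN (2.5 equiv), THF, 0 °C to rt; NaOH, H2O2, 0 °C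
Reagents that add atoms: hydrogen peroxide, OO
Why: Anti-Markovnikov hydroboration–oxidation of the monosubstituted alkene places the hydroxyl on the terminal carbon and creates no stereocentre.

Step 10
Reactants: 18 1,4-diol
Product: 20 (4S,5R)-5-ArB-4-methyldihydrofuran-2(3H)-one, via lactol 19 (not isolated)
Conditions: TEMPO (15 mol %), PhI(OAc)2 (2.5 equiv), CH2Cl2, rt
Reagents that add atoms: none
Why: In this oxoammonium-mediated oxidative lactonisation the primary alcohol is oxidised first, the aldehyde is caught by the C5 hydroxyl as lactol 19, and the lactol is oxidised on to the lactone before the secondary benzylic alcohol can react.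

Step 11
Reactants: 20 lactone
Product: 22 (3S,4S,5R)-5-ArB-3,4-dimethyldihydrofuran-2(3H)-one, via lithium enolate 21 (not isolated)
Conditions: LiN(i-Pr)2, THF, −78 °C; MeI, −78 to −40 °C
Reagents that add atoms: iodomethane, CI
Why: In this diastereoselective lactone enolate alkylation the C4 methyl and the C5 aryl share one face of the ring, so MeI approaches from the other face and sets C3 trans to the C4 methyl.

Step 12
Reactants: 22 dimethyl lactone
Product: 23 (1R,2S,3S)-1-ArB-2,3-dimethylbutane-1,4-diol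
Conditions: LiAlH4, THF, 0 °C
Reagents that add atoms: none
Why: Hydride reduction of the lactone to the diol turns the carbonyl carbon into the future C2 as CH2OH and touches no stereocentre or silyl ether.

Step 13
Reactants: 23 diol
Product: 24 bis(triethylsilyl) ether of 23
Conditions: TESCl (2.5 equiv), imidazole, DMAP (cat.), CH2Cl2, 0 °C to rt
Reagents that add atoms: chlorotriethylsilane, CC[Si](Cl)(CC)CC
Why: Both hydroxyls are silylated because a free C5 hydroxyl beside a C2 leaving group would close by 5-exo-tet displacement to a tetrahydrofuran that lacks ring A.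

Step 14
Reactants: 24 bis-TES ether
Product: 25 (2S,3S,4R)-4-ArB-2,3-dimethyl-4-(triethylsilyloxy)butan-1-ol
Conditions: PPTS (10 mol %), MeOH–CH2Cl2, −10 °C
Reagents that add atoms: none
Why: Acid-catalysed methanolysis of silyl ethers is governed by steric access to silicon, so the primary TES ether should fall well before the hindered secondary benzylic TES and TBS ethers.

Step 15
Reactants: 25 primary alcohol
Product: 26 (1R,2S,3S)-1-ArB-4-iodo-2,3-dimethyl-1-(triethylsilyloxy)butane
Conditions: I2, PPh3, imidazole, CH2Cl2, 0 °C, dark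
Reagents that add atoms: iodine, II
Why: Appel-type iodination displaces the alkoxyphosphonium group by SN2 at the primary carbon, and the imidazole buffer protects the silyl ethers.

Step 16
Reactants: 7 4-bromo-2-methoxyphenol
Product: 27 (4-bromo-2-methoxyphenoxy)triethylsilane
Conditions: TESCl, imidazole, CH2Cl2, 0 °C to rt
Reagents that add atoms: chlorotriethylsilane, CC[Si](Cl)(CC)CC
Why: Phenol silylation removes the acidic proton that would destroy the alkylzinc reagent, and the TES group is chosen so that it leaves together with the C5 TES ether in step 18.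

Step 17
Reactants: 26 iodide; 27 aryl bromide
Product: 29 (1R,2S,3R)-1-ArB-2,3-dimethyl-1-(triethylsilyloxy)-4-[3-methoxy-4-(triethylsilyloxy)phenyl]butane, via alkylzinc iodide 28 (not isolated)
Conditions: Zn dust (activated with BrCH2CH2Br and Me3SiCl), LiCl, THF, 40 °C; then 27, Pd(OAc)2 (3 mol %), SPhos (6 mol %), THF, rt to 50 °C
Reagents that add atoms: none
Why: Negishi sp3–sp2 cross-coupling of a primary β-branched alkylzinc iodide with an aryl bromide under a bulky biarylphosphine ligand forms C2–ring A, tolerates the silyl ethers and leaves C3 untouched because the metal sits on C2.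

Step 18
Reactants: 29 coupled bis-TES ether
Product: 30 (1R,2S,3R)-1-ArB-4-(4-hydroxy-3-methoxyphenyl)-2,3-dimethylbutan-1-ol (phenol alcohol)
Conditions: HF·pyridine, pyridine, THF, 0 °C
Reagents that add atoms: none
Why: Buffered fluoride desilylation removes the aryl and the secondary TES ethers much faster than the hindered secondary TBS ether at C7, and the pyridine buffer should keep the benzylic C5–O bond from ionising.

Step 19
Reactants: 30 phenol alcohol
Product: 32 4-[(2S,3S,4S,5R)-5-ArB-3,4-dimethyltetrahydrofuran-2-yl]-2-methoxyphenol, via p-quinone methide 31 (not isolated)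
Conditions: Ag2O (1.5 equiv), 4 Å molecular sieves, CH2Cl2 (0.005 M), dark, rt; filtration through Celite
Reagents that add atoms: none
Why: Ag2O takes two electrons and two protons (the phenolic O–H and one benzylic C2–H) from ring A to give p-quinone methide 31, whose exocyclic carbon C2 is then attacked by the C5 hydroxyl in a 1,6-oxa-conjugate addition that forms O1–C2 and restores the aromaticity of ring A. The closest known reaction types are the Ag2O oxidation of 4-alkyl-2-methoxyphenols to p-quinone methides and the intramolecular hydroxyl capture of such methides that builds the tetrahydrofuran rings of lignans. Ring T closes in the 5-exo-trig mode, because the attacked C2=C1 bond to ring A lies outside the forming ring. The new stereocentre C2 is controlled by C3: A(1,3) strain holds the C3 hydrogen in the plane of the methide, the tether reaches C2 from the face that carries C4, and ring A ends trans to the C3 methyl (2S), which is also the more stable arrangement and can be reached by reversible addition at C2 alone. The chemoselectivity needed is secured by the substrate, since rings B and C are fully etherified and the C7 hydroxyl is silylated, so only ring A is oxidised and the acid-labile cis C4/C5 benzylic C–O bond is never ionised. High dilution, sieves and a small excess of oxidant are chosen to hold back phenoxyl coupling, water capture and a second oxidation of 32.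

Step 20
Reactants: 32 ring-closed phenol; 6 (R)-tosyloxy ketone
Product: 33 (S)-1-(3,4-dimethoxyphenyl)-2-{4-[(2S,3S,4S,5R)-5-ArB-3,4-dimethyltetrahydrofuran-2-yl]-2-methoxyphenoxy}propan-1-one
Conditions: BEMP (1.0 equiv), 6 (1.1 equiv), CH2Cl2, rt
Reagents that add atoms: none
Why: SN2 etherification as in step 4 inverts the tosylate carbon to (8S) on ring A, and any base-induced reversible opening at C2 can only return the favoured 2,3-trans ring before alkylation locks it.

Step 21
Reactants: 33 aryloxy ketone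
Product: 34 mono-TBS ether of the target, with the ring A side chain (7R,8S) and its hydroxyl free
Conditions: Zn(BH4)2 (ethereal stock solution), Et2O–CH2Cl2, −20 °C
Reagents that add atoms: none
Why: The Cram-chelate reduction of step 5 is repeated, with hydride delivered from the face of the C8 hydrogen in the zinc chelate to set (7R) and so the second erythro pair.

Step 22
Reactants: 34 mono-TBS ether
Product: 35 target CNP0116650.8
Conditions: TBAF, THF, 0 °C to rt
Reagents that add atoms: none
Why: Fluoride cleaves the Si–O bond under non-acidic conditions, so no benzylic ether is ionised and no stereocentre is touched.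

## Compound list

1 | methyl (R)-lactate | C[C@@H](O)C(=O)OC | starting material
2 | (R)-2-hydroxy-N-methoxy-N-methylpropanamide | C[C@@H](O)C(=O)N(C)OC | intermediate
3 | 4-bromo-1,2-dimethoxybenzene | COc1ccc(Br)cc1OC | starting material
4 | 3,4-dimethoxyphenylmagnesium bromide | COc1ccc([Mg]Br)cc1OC | intermediate
5 | (R)-1-(3,4-dimethoxyphenyl)-2-hydroxypropan-1-one | C[C@@H](O)C(=O)c1ccc(OC)c(OC)c1 | intermediate
6 | (R)-1-(3,4-dimethoxyphenyl)-1-oxopropan-2-yl tosylate | C[C@@H](OS(=O)(=O)c1ccc(C)cc1)C(=O)c1ccc(OC)c(OC)c1 | intermediate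
7 | 4-bromo-2-methoxyphenol | COc1cc(Br)ccc1O | starting material
8 | (S)-2-(4-bromo-2-methoxyphenoxy)-1-(3,4-dimethoxyphenyl)propan-1-one | Brc1ccc(O[C@@H](C)C(=O)c2ccc(OC)c(OC)c2)c(OC)c1 | intermediate
9 | (1R,2S)-2-(4-bromo-2-methoxyphenoxy)-1-(3,4-dimethoxyphenyl)propan-1-ol | Brc1ccc(O[C@@H](C)[C@H](O)c2ccc(OC)c(OC)c2)c(OC)c1 | intermediate
10 | ArB–Br (TBS ether of 9) | Brc1ccc(O[C@@H](C)[C@H](O[Si](C)(C)C(C)(C)C)c2ccc(OC)c(OC)c2)c(OC)c1 | intermediate
11 | ArB–Li | [Li]c1ccc(O[C@@H](C)[C@H](O[Si](C)(C)C(C)(C)C)c2ccc(OC)c(OC)c2)c(OC)c1 | intermediate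
12 | ArB–CHO | O=Cc1ccc(O[C@@H](C)[C@H](O[Si](C)(C)C(C)(C)C)c2ccc(OC)c(OC)c2)c(OC)c1 | intermediate
13 | cis-2-butene | C/C=C\C | starting material
14 | (Z)-crotylpotassium | C/C=C\[CH2-].[K+] | intermediate
15 | (Z)-crotyldiisopinocampheylborane, Ipc groups from (−)-α-pinene | C/C=C\CB([C@H]1C[C@H]2C[C@@H]([C@@H]1C)C2(C)C)[C@H]1C[C@H]2C[C@@H]([C@@H]1C)C2(C)C | intermediate
16 | (1R,2S)-1-ArB-2-methylbut-3-en-1-ol | O[C@@H](c1ccc(O[C@@H](C)[C@H](O[Si](C)(C)C(C)(C)C)c2ccc(OC)c(OC)c2)c(OC)c1)[C@@H](C)C=C | intermediate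
17 | B-alkyl-9-BBN adduct of 16 | O[C@@H](c1ccc(O[C@@H](C)[C@H](O[Si](C)(C)C(C)(C)C)c2ccc(OC)c(OC)c2)c(OC)c1)[C@@H](C)CCB3C4CCCC3CCC4 | intermediate
18 | (1R,2S)-1-ArB-2-methylbutane-1,4-diol | O[C@@H](c1ccc(O[C@@H](C)[C@H](O[Si](C)(C)C(C)(C)C)c2ccc(OC)c(OC)c2)c(OC)c1)[C@@H](C)CCO | intermediate
19 | (4S,5R)-5-ArB-4-methyltetrahydrofuran-2-ol (lactol, anomers) | O3[C@@H](c1ccc(O[C@@H](C)[C@H](O[Si](C)(C)C(C)(C)C)c2ccc(OC)c(OC)c2)c(OC)c1)[C@@H](C)CC3O | intermediate
20 | (4S,5R)-5-ArB-4-methyldihydrofuran-2(3H)-one | O3[C@@H](c1ccc(O[C@@H](C)[C@H](O[Si](C)(C)C(C)(C)C)c2ccc(OC)c(OC)c2)c(OC)c1)[C@@H](C)CC3=O | intermediate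
21 | lithium enolate of 20 | O3[C@@H](c1ccc(O[C@@H](C)[C@H](O[Si](C)(C)C(C)(C)C)c2ccc(OC)c(OC)c2)c(OC)c1)[C@@H](C)C=C3O[Li] | intermediate
22 | (3S,4S,5R)-5-ArB-3,4-dimethyldihydrofuran-2(3H)-one | O3[C@@H](c1ccc(O[C@@H](C)[C@H](O[Si](C)(C)C(C)(C)C)c2ccc(OC)c(OC)c2)c(OC)c1)[C@@H](C)[C@H](C)C3=O | intermediate
23 | (1R,2S,3S)-1-ArB-2,3-dimethylbutane-1,4-diol | O[C@@H](c1ccc(O[C@@H](C)[C@H](O[Si](C)(C)C(C)(C)C)c2ccc(OC)c(OC)c2)c(OC)c1)[C@@H](C)[C@H](C)CO | intermediate
24 | bis(triethylsilyl) ether of 23 | CC[Si](CC)(CC)O[C@@H](c1ccc(O[C@@H](C)[C@H](O[Si](C)(C)C(C)(C)C)c2ccc(OC)c(OC)c2)c(OC)c1)[C@@H](C)[C@H](C)CO[Si](CC)(CC)CC | intermediate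
25 | (2S,3S,4R)-4-ArB-2,3-dimethyl-4-(triethylsilyloxy)butan-1-ol | CC[Si](CC)(CC)O[C@@H](c1ccc(O[C@@H](C)[C@H](O[Si](C)(C)C(C)(C)C)c2ccc(OC)c(OC)c2)c(OC)c1)[C@@H](C)[C@H](C)CO | intermediate
26 | (1R,2S,3S)-1-ArB-4-iodo-2,3-dimethyl-1-(triethylsilyloxy)butane | CC[Si](CC)(CC)O[C@@H](c1ccc(O[C@@H](C)[C@H](O[Si](C)(C)C(C)(C)C)c2ccc(OC)c(OC)c2)c(OC)c1)[C@@H](C)[C@H](C)CI | intermediate
27 | (4-bromo-2-methoxyphenoxy)triethylsilane | COc1cc(Br)ccc1O[Si](CC)(CC)CC | intermediate
28 | alkylzinc iodide from 26 | CC[Si](CC)(CC)O[C@@H](c1ccc(O[C@@H](C)[C@H](O[Si](C)(C)C(C)(C)C)c2ccc(OC)c(OC)c2)c(OC)c1)[C@@H](C)[C@H](C)C[Zn]I | intermediate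
29 | Negishi product, C5 and ring A oxygens as TES ethers | CC[Si](CC)(CC)O[C@@H](c1ccc(O[C@@H](C)[C@H](O[Si](C)(C)C(C)(C)C)c2ccc(OC)c(OC)c2)c(OC)c1)[C@@H](C)[C@H](C)Cc3ccc(O[Si](CC)(CC)CC)c(OC)c3 | intermediate
30 | (1R,2S,3R)-1-ArB-4-(4-hydroxy-3-methoxyphenyl)-2,3-dimethylbutan-1-ol | O[C@@H](c1ccc(O[C@@H](C)[C@H](O[Si](C)(C)C(C)(C)C)c2ccc(OC)c(OC)c2)c(OC)c1)[C@@H](C)[C@H](C)Cc1ccc(O)c(OC)c1 | intermediate
31 | p-quinone methide of 30 (geometry at the exocyclic C=C not defined) | O[C@@H](c1ccc(O[C@@H](C)[C@H](O[Si](C)(C)C(C)(C)C)c2ccc(OC)c(OC)c2)c(OC)c1)[C@@H](C)[C@H](C)C=C3C=CC(=O)C(OC)=C3 | intermediate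
32 | 4-[(2S,3S,4S,5R)-5-ArB-3,4-dimethyltetrahydrofuran-2-yl]-2-methoxyphenol | Oc1ccc([C@H]2O[C@@H](c3ccc(O[C@@H](C)[C@H](O[Si](C)(C)C(C)(C)C)c4ccc(OC)c(OC)c4)c(OC)c3)[C@@H](C)[C@@H]2C)cc1OC | intermediate
33 | (8S)-aryloxy ketone on ring A | COc1ccc(C(=O)[C@H](C)Oc2ccc([C@H]3O[C@@H](c4ccc(O[C@@H](C)[C@H](O[Si](C)(C)C(C)(C)C)c5ccc(OC)c(OC)c5)c(OC)c4)[C@@H](C)[C@@H]3C)cc2OC)cc1OC | intermediate
34 | mono-TBS ether of the target | COc1ccc([C@@H](O)[C@H](C)Oc2ccc([C@H]3O[C@@H](c4ccc(O[C@@H](C)[C@H](O[Si](C)(C)C(C)(C)C)c5ccc(OC)c(OC)c5)c(OC)c4)[C@@H](C)[C@@H]3C)cc2OC)cc1OC | intermediate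
35 | CNP0116650.8 | COc1ccc([C@@H](O)[C@H](C)Oc2ccc([C@H]3O[C@@H](c4ccc(O[C@@H](C)[C@H](O)c5ccc(OC)c(OC)c5)c(OC)c4)[C@@H](C)[C@@H]3C)cc2OC)cc1OC | target

## Step count and risks

Total step count: 22.
Longest linear sequence: 21 (steps 1–15 and 17–22). Step 16 is a one-step branch.

**Step 19 (key step).**
- What may go wrong: coupling of the phenoxyl radical at the free ortho position of ring A may outrun the second oxidation. The water formed may capture the methide. The product phenol may be oxidised a second time at C2. Facial selectivity at C2 may be incomplete.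
- Fallback: the same methide is made without an oxidant, by 1,6-elimination.
- It sets out from 25, which Dess–Martin periodinane oxidises to the aldehyde F1.
- The aryllithium F2, made from 27 with n-BuLi at −78 °C, adds to F1 to give the C2 carbinol F3. Its C2 epimers do not matter, because C2 is flattened later.
- Ac2O and pyridine convert F3 into the benzylic acetate F4.
- HF·pyridine removes both TES groups to give the 4-hydroxybenzyl acetate F5. On treatment with NaHCO3 this loses acetic acid to give 31, which closes as in the main route.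
- The fallback comes back at 32.

**Step 21 (and its early twin, step 5).**
- What may go wrong: the aryl ether oxygen may bind zinc too weakly. An open Felkin–Anh transition state then competes and facial selectivity drifts toward the threo alcohol.
- Fallback: the order of bond formation is changed so that the C7–ring D bond is made last.
- It sets out from 32, which undergoes a Mitsunobu etherification with 1 (PPh3, DIAD, THF) with inversion to give the (S)-aryloxy ester F6.
- i-Bu2AlH at −78 °C gives the aldehyde F7.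
- Grignard reagent 4 adds to F7 at −78 °C under polar Felkin–Anh control, anti to the aryloxy group, which leads to (7R,8S).
- The fallback comes back at 34.

**Step 17.**
- What may go wrong: zinc insertion may be slow, or the alkylzinc may be protonated. The alkylpalladium intermediate may undergo β-hydride elimination. Oxidative addition of the electron-rich bromide may be sluggish.
- Fallback: the polarity of the coupling is reversed.
- It sets out from 26 and 27. Bromide 27 is converted with Mg in THF into the arylmagnesium bromide F8.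
- F8 displaces the primary iodide of 26 under Li2CuCl4 catalysis at −20 to 0 °C.
- The fallback comes back at 29.

## Further compounds

F1 | step 19 | (2S,3S,4R)-4-ArB-2,3-dimethyl-4-(triethylsilyloxy)butanal | CC[Si](CC)(CC)O[C@@H](c1ccc(O[C@@H](C)[C@H](O[Si](C)(C)C(C)(C)C)c2ccc(OC)c(OC)c2)c(OC)c1)[C@@H](C)[C@H](C)C=O
F2 | step 19 | 3-methoxy-4-(triethylsilyloxy)phenyllithium | [Li]c1ccc(O[Si](CC)(CC)CC)c(OC)c1
F3 | step 19 | C2 carbinol, both C2 epimers, C5 and ring A oxygens as TES ethers | CC[Si](CC)(CC)O[C@@H](c1ccc(O[C@@H](C)[C@H](O[Si](C)(C)C(C)(C)C)c2ccc(OC)c(OC)c2)c(OC)c1)[C@@H](C)[C@H](C)C(O)c3ccc(O[Si](CC)(CC)CC)c(OC)c3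
F4 | step 19 | C2 acetate of F3 | CC[Si](CC)(CC)O[C@@H](c1ccc(O[C@@H](C)[C@H](O[Si](C)(C)C(C)(C)C)c2ccc(OC)c(OC)c2)c(OC)c1)[C@@H](C)[C@H](C)C(OC(C)=O)c3ccc(O[Si](CC)(CC)CC)c(OC)c3
F5 | step 19 | 4-hydroxybenzyl acetate with free C5 hydroxyl | O[C@@H](c1ccc(O[C@@H](C)[C@H](O[Si](C)(C)C(C)(C)C)c2ccc(OC)c(OC)c2)c(OC)c1)[C@@H](C)[C@H](C)C(OC(C)=O)c3ccc(O)c(OC)c3
F6 | step 21 | methyl (S)-2-aryloxypropanoate of 32 | COC(=O)[C@H](C)Oc1ccc([C@H]2O[C@@H](c3ccc(O[C@@H](C)[C@H](O[Si](C)(C)C(C)(C)C)c4ccc(OC)c(OC)c4)c(OC)c3)[C@@H](C)[C@@H]2C)cc1OC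
F7 | step 21 | (S)-2-aryloxypropanal of 32 | O=C[C@H](C)Oc1ccc([C@H]2O[C@@H](c3ccc(O[C@@H](C)[C@H](O[Si](C)(C)C(C)(C)C)c4ccc(OC)c(OC)c4)c(OC)c3)[C@@H](C)[C@@H]2C)cc1OC
F8 | step 17 | 3-methoxy-4-(triethylsilyloxy)phenylmagnesium bromide | Br[Mg]c1ccc(O[Si](CC)(CC)CC)c(OC)c1
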